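**Target:** (3E,4R,5R)-5-(3,4-dihydroxyphenyl)-4-(3,5-dihydroxyphenyl)-3-[(4-hydroxy-3-methoxyphenyl)methylidene]oxolan-2-one. The two aryl groups on C4 and C5 are trans; the arylidene aryl is anti to the lactone C=O.

Lactone numbering: O1, C2(=O), C3, C4, C5. Ring A = guaiacyl ring on the exocyclic CH; ring B = catechol ring on C5; ring C = resorcinol ring on C4. TBS = tert-butyldimethylsilyl, TIPS = triisopropylsilyl.

## Retrosynthetic overview

1. Target ⇒ penta-silyl ether 25 (global desilylation) ⇒ trans-4,5-diaryl lactone 16 + O-TBS-vanillin 22 (C3=CH by aldol condensation, ring A attached last).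
2. Lactone 16 ⇒ γ-keto ester 14: oxazaborolidine reduction sets C5, then O1–C2 lactonisation closes the only ring made in the synthesis.
3. Key disconnection C4–ring C: 14 ⇒ racemic α-bromo ketone 7 + arylzinc 13 by a stereoconvergent nickel-catalysed radical arylation that sets C4.
4. 7 ⇒ catechol + succinic anhydride (Friedel–Crafts); 13 ⇒ resorcinol (C–H borylation, bromination); 22 ⇒ catechol + MeI + glyoxylic acid.
5. Ring order: the three benzene rings are bought; the lactone ring is formed in step 7.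

Assumption: the sense of induction of the nickel–pybox catalyst (step 6) and of the oxazaborolidine (step 7) is assigned by analogy with simple aryl alkyl ketones and is confirmed on the first run; the antipodal ligand is used if the sense is opposite.

## Route

Step 1
Reactants: 1 catechol; 2 succinic anhydride
Product: 4 methyl 4-(3,4-dihydroxyphenyl)-4-oxobutanoate, via keto acid 3 (not isolated)
Conditions: AlCl3 (4 equiv), 1,2-dichloroethane/PhNO2, 0 → 80 °C; then MeOH (excess), reflux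
Reagents that add atoms: methanol, CO
Why: Friedel–Crafts acylation (O-acylation then Fries-type C-acylation under excess AlCl3) goes para to one hydroxyl of catechol, and the HCl formed on the methanol quench drives Fischer esterification of the acid; no stereocentre is formed.

Step 2
Reactants: 4 methyl 4-(3,4-dihydroxyphenyl)-4-oxobutanoate
Product: 5 methyl 4-[3,4-bis(tert-butyldimethylsilyloxy)phenyl]-4-oxobutanoate
Conditions: TBSCl (2.4 equiv), imidazole, DMF, 25 °C
Reagents that add atoms: tert-butyldimethylsilyl chloride, CC(C)(C)[Si](C)(C)Cl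
Why: Standard silyl ether protection of both phenols, needed because the later organozinc, borane and amide-base steps do not tolerate free catechol OH groups.

Step 3
Reactants: 5 methyl 4-[3,4-bis(tert-butyldimethylsilyloxy)phenyl]-4-oxobutanoate
Product: 7 racemic methyl 3-bromo-4-[3,4-bis(tert-butyldimethylsilyloxy)phenyl]-4-oxobutanoate, via silyl enol ether 6 (not isolated)
Conditions: TMSOTf, Et3N, CH2Cl2, 0 °C; then NBS, THF, −78 → 0 °C
Reagents that add atoms: N-bromosuccinimide, BrN1C(=O)CCC1=O; trimethylsilyl triflate, C[Si](C)(C)OS(=O)(=O)C(F)(F)F (silicon in 6 only)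
Why: Soft enolisation gives the ketone-derived silyl enol ether only (the ketone has one enolisable side and the ester is not silylated), and electrophilic α-bromination with NBS then avoids ring bromination; the bromide is racemic, which is irrelevant because the next step is stereoconvergent.

Step 4
Reactants: 8 resorcinol
Product: 9 1,3-bis(triisopropylsilyloxy)benzene
Conditions: TIPSCl (2.3 equiv), imidazole, DMF, 25 → 40 °C
Reagents that add atoms: triisopropylsilyl chloride, CC(C)[Si](Cl)(C(C)C)C(C)C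
Why: Silyl ether protection with bulky groups that also block C2, C4 and C6 sterically for the following C–H borylation.

Step 5
Reactants: 9 1,3-bis(triisopropylsilyloxy)benzene
Product: 11 1-bromo-3,5-bis(triisopropylsilyloxy)benzene, via arylboronate 10 (not isolated)
Conditions: [Ir(cod)(OMe)]2 (1.5 mol%), 4,4'-di-tert-butyl-2,2'-bipyridine (3 mol%), B2pin2 (1.0 equiv), THF, 80 °C; then CuBr2 (3.5 equiv), MeOH/H2O, 80 °C
Reagents that add atoms: copper dibromide, Br[Cu]Br; bis(pinacolato)diboron, CC1(C)OB(OC1(C)C)B1OC(C)(C)C(C)(C)O1 (boron in 10 only)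
Why: Iridium-catalysed C–H borylation is sterically controlled and takes the only C–H with no ortho substituent (C5, meta to both oxygens), a position not reachable by electrophilic substitution, and CuBr2 bromodeboronation converts the boronate to the bromide in the same pot.

Step 6
Reactants: 7 racemic methyl 3-bromo-4-[3,4-bis(tert-butyldimethylsilyloxy)phenyl]-4-oxobutanoate; 11 1-bromo-3,5-bis(triisopropylsilyloxy)benzene
Product: 14 methyl (3S)-4-[3,4-bis(tert-butyldimethylsilyloxy)phenyl]-3-[3,5-bis(triisopropylsilyloxy)phenyl]-4-oxobutanoate, via aryl Grignard reagent 12 (not isolated), via arylzinc iodide 13 (not isolated)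
Conditions: 11, Mg, LiCl, THF, 40 °C; ZnI2, THF, 25 °C; then 7 (limiting, 13 in 1.3 equiv), NiCl2·glyme (5 mol%), (R,R)-Ph-pybox [2,6-bis((4R)-4-phenyl-4,5-dihydro-1,3-oxazol-2-yl)pyridine] (6.5 mol%), glyme/THF, −30 °C
Reagents that add atoms: magnesium, [Mg] (in 12 only); zinc diiodide, I[Zn]I (in 13 only)
Why: Stereoconvergent nickel-catalysed Negishi α-arylation, in which a monovalent nickel–aryl species abstracts bromine from either enantiomer of 7 to give a planar α-keto radical at C4 that is captured in the chiral pybox–nickel sphere, so reductive elimination from trivalent nickel forms the C4–aryl bond and sets (S)-C4 under catalyst control at a temperature where the labile α-aryl ketone does not racemise.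

Step 7
Reactants: 14 methyl (3S)-4-[3,4-bis(tert-butyldimethylsilyloxy)phenyl]-3-[3,5-bis(triisopropylsilyloxy)phenyl]-4-oxobutanoate
Product: 16 (4S,5R)-5-[3,4-bis(tert-butyldimethylsilyloxy)phenyl]-4-[3,5-bis(triisopropylsilyloxy)phenyl]oxolan-2-one, via hydroxy ester 15 (not isolated)
Conditions: (S)-2-methyl-CBS-oxazaborolidine (20 mol%), BH3·SMe2 (0.7 equiv), THF, −20 °C; MeOH quench; then pyridinium p-toluenesulfonate (cat.), PhMe, 60 °C
Reagents that add atoms: none
Why: Corey–Bakshi–Shibata reduction delivers hydride to the aryl ketone under catalyst control (aryl as the large group) to give the (4R)-carbinol under non-basic conditions that leave C4 untouched, and lactonisation by acyl substitution with retention then gives the trans lactone.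

Step 8
Reactants: 1 catechol
Product: 17 2-methoxyphenol (guaiacol)
Conditions: MeI (1.0 equiv), K2CO3 (1.0 equiv), acetone, 56 °C, catechol in 1.5-fold excess; veratrole removed by base extraction, catechol by water wash
Reagents that add atoms: iodomethane, CI
Why: Williamson mono-O-methylation, held at the mono-ether stage by limiting base and electrophile with excess diol.

Step 9
Reactants: 17 2-methoxyphenol; 18 glyoxylic acid
Product: 21 4-hydroxy-3-methoxybenzaldehyde (vanillin), via mandelic acid 19 (not isolated), via arylglyoxylic acid 20 (not isolated)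
Conditions: NaOH, H2O, 30 °C; then O2 (1 atm), CuSO4 (5 mol%), NaOH aq., 95 °C; then H2SO4 to pH 2, 70 °C
Reagents that add atoms: none
Why: Electrophilic aromatic hydroxyalkylation of the phenoxide with glyoxylate goes para to the free OH (not para to OMe), and oxidative decarboxylation of the mandelic acid (oxidation to the α-keto acid, then loss of CO2) gives the aldehyde.

Step 10
Reactants: 21 4-hydroxy-3-methoxybenzaldehyde
Product: 22 4-(tert-butyldimethylsilyloxy)-3-methoxybenzaldehyde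
Conditions: TBSCl (1.2 equiv), imidazole, DMF, 25 °C
Reagents that add atoms: tert-butyldimethylsilyl chloride, CC(C)(C)[Si](C)(C)Cl
Why: Silyl ether protection, needed because a phenoxide aldehyde is a poor electrophile for the lactone enolate.

Step 11
Reactants: 16 (4S,5R)-5-[3,4-bis(tert-butyldimethylsilyloxy)phenyl]-4-[3,5-bis(triisopropylsilyloxy)phenyl]oxolan-2-one; 22 4-(tert-butyldimethylsilyloxy)-3-methoxybenzaldehyde
Product: 25 (3E,4R,5R)-5-[3,4-bis(tert-butyldimethylsilyloxy)phenyl]-4-[3,5-bis(triisopropylsilyloxy)phenyl]-3-{[4-(tert-butyldimethylsilyloxy)-3-methoxyphenyl]methylidene}oxolan-2-one, via lithium aldolate 23 (not isolated), via aldol mesylate 24 (not isolated)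
Conditions: lithium diisopropylamide (1.1 equiv), THF, −78 °C; 22; then MsCl, −78 → 0 °C; then DBU, 0 → 25 °C
Reagents that add atoms: methanesulfonyl chloride, CS(Cl)(=O)=O (in 24 only); lithium diisopropylamide, [Li]N(C(C)C)C(C)C (lithium in 23 only)
Why: Aldol condensation (enolate addition, mesylation, E1cB elimination) gives the conjugated (E)-arylidene lactone, the thermodynamically preferred isomer with the aryl anti to C=O; C4–H is not acidic and C5 is not touched, so both stereocentres persist (the descriptor at C4 changes from S to R only because C3 gains priority).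

Step 12
Reactants: 25 penta-silyl ether of the target
Product: 26 (3E,4R,5R)-5-(3,4-dihydroxyphenyl)-4-(3,5-dihydroxyphenyl)-3-[(4-hydroxy-3-methoxyphenyl)methylidene]oxolan-2-one
Conditions: Bu4NF (6 equiv), AcOH (6 equiv), THF, 0 → 25 °C
Reagents that add atoms: none
Why: Fluoride-mediated desilylation of all five aryl silyl ethers, buffered with acetic acid so that no free p-phenoxide forms that could open the benzylic lactone through a quinone methide; the methyl ether, alkene and lactone are inert.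

## Compound list

1 | catechol | Oc1ccccc1O | starting material
2 | succinic anhydride | O=C1CCC(=O)O1 | starting material
3 | 4-(3,4-dihydroxyphenyl)-4-oxobutanoic acid | OC(=O)CCC(=O)c1ccc(O)c(O)c1 | intermediate
4 | methyl 4-(3,4-dihydroxyphenyl)-4-oxobutanoate | COC(=O)CCC(=O)c1ccc(O)c(O)c1 | intermediate
5 | methyl 4-[3,4-bis(TBS-oxy)phenyl]-4-oxobutanoate | COC(=O)CCC(=O)c1ccc(O[Si](C)(C)C(C)(C)C)c(O[Si](C)(C)C(C)(C)C)c1 | intermediate
6 | methyl (3Z)-4-[3,4-bis(TBS-oxy)phenyl]-4-(trimethylsilyloxy)but-3-enoate | COC(=O)C/C=C(\O[Si](C)(C)C)c1ccc(O[Si](C)(C)C(C)(C)C)c(O[Si](C)(C)C(C)(C)C)c1 | intermediate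
7 | racemic methyl 3-bromo-4-[3,4-bis(TBS-oxy)phenyl]-4-oxobutanoate | COC(=O)CC(Br)C(=O)c1ccc(O[Si](C)(C)C(C)(C)C)c(O[Si](C)(C)C(C)(C)C)c1 | intermediate
8 | resorcinol | Oc1cccc(O)c1 | starting material
9 | 1,3-bis(TIPS-oxy)benzene | CC(C)[Si](Oc1cccc(O[Si](C(C)C)(C(C)C)C(C)C)c1)(C(C)C)C(C)C | intermediate
10 | 2-[3,5-bis(TIPS-oxy)phenyl]-4,4,5,5-tetramethyl-1,3,2-dioxaborolane | CC(C)[Si](Oc1cc(B2OC(C)(C)C(C)(C)O2)cc(O[Si](C(C)C)(C(C)C)C(C)C)c1)(C(C)C)C(C)C | intermediate
11 | 1-bromo-3,5-bis(TIPS-oxy)benzene | CC(C)[Si](Oc1cc(Br)cc(O[Si](C(C)C)(C(C)C)C(C)C)c1)(C(C)C)C(C)C | intermediate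
12 | [3,5-bis(TIPS-oxy)phenyl]magnesium bromide | CC(C)[Si](Oc1cc([Mg]Br)cc(O[Si](C(C)C)(C(C)C)C(C)C)c1)(C(C)C)C(C)C | intermediate
13 | [3,5-bis(TIPS-oxy)phenyl]zinc iodide | CC(C)[Si](Oc1cc([Zn]I)cc(O[Si](C(C)C)(C(C)C)C(C)C)c1)(C(C)C)C(C)C | intermediate
14 | methyl (3S)-4-[3,4-bis(TBS-oxy)phenyl]-3-[3,5-bis(TIPS-oxy)phenyl]-4-oxobutanoate | COC(=O)C[C@@H](c1cc(O[Si](C(C)C)(C(C)C)C(C)C)cc(O[Si](C(C)C)(C(C)C)C(C)C)c1)C(=O)c1ccc(O[Si](C)(C)C(C)(C)C)c(O[Si](C)(C)C(C)(C)C)c1 | intermediate
15 | methyl (3S,4R)-4-[3,4-bis(TBS-oxy)phenyl]-3-[3,5-bis(TIPS-oxy)phenyl]-4-hydroxybutanoate | COC(=O)C[C@@H](c1cc(O[Si](C(C)C)(C(C)C)C(C)C)cc(O[Si](C(C)C)(C(C)C)C(C)C)c1)[C@@H](O)c1ccc(O[Si](C)(C)C(C)(C)C)c(O[Si](C)(C)C(C)(C)C)c1 | intermediate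
16 | (4S,5R)-5-[3,4-bis(TBS-oxy)phenyl]-4-[3,5-bis(TIPS-oxy)phenyl]oxolan-2-one (trans) | O=C1C[C@@H](c2cc(O[Si](C(C)C)(C(C)C)C(C)C)cc(O[Si](C(C)C)(C(C)C)C(C)C)c2)[C@H](c2ccc(O[Si](C)(C)C(C)(C)C)c(O[Si](C)(C)C(C)(C)C)c2)O1 | intermediate
17 | 2-methoxyphenol | COc1ccccc1O | intermediate
18 | glyoxylic acid | O=CC(=O)O | starting material
19 | racemic 2-hydroxy-2-(4-hydroxy-3-methoxyphenyl)acetic acid | COc1cc(C(O)C(=O)O)ccc1O | intermediate
20 | 2-(4-hydroxy-3-methoxyphenyl)-2-oxoacetic acid | COc1cc(C(=O)C(=O)O)ccc1O | intermediate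
21 | 4-hydroxy-3-methoxybenzaldehyde | COc1cc(C=O)ccc1O | intermediate
22 | 4-(TBS-oxy)-3-methoxybenzaldehyde | COc1cc(C=O)ccc1O[Si](C)(C)C(C)(C)C | intermediate
23 | lithium aldolate of 16 with 22 (mixture at C3 and the carbinol carbon; 4,5-trans) | COc1cc(C(O[Li])C2C(=O)O[C@@H](c3ccc(O[Si](C)(C)C(C)(C)C)c(O[Si](C)(C)C(C)(C)C)c3)[C@@H]2c2cc(O[Si](C(C)C)(C(C)C)C(C)C)cc(O[Si](C(C)C)(C(C)C)C(C)C)c2)ccc1O[Si](C)(C)C(C)(C)C | intermediate
24 | methanesulfonate of the aldol adduct (same mixture) | COc1cc(C(OS(C)(=O)=O)C2C(=O)O[C@@H](c3ccc(O[Si](C)(C)C(C)(C)C)c(O[Si](C)(C)C(C)(C)C)c3)[C@@H]2c2cc(O[Si](C(C)C)(C(C)C)C(C)C)cc(O[Si](C(C)C)(C(C)C)C(C)C)c2)ccc1O[Si](C)(C)C(C)(C)C | intermediate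
25 | (3E,4R,5R)-penta-silyl ether of the target | COc1cc(/C=C2/C(=O)O[C@@H](c3ccc(O[Si](C)(C)C(C)(C)C)c(O[Si](C)(C)C(C)(C)C)c3)[C@@H]2c2cc(O[Si](C(C)C)(C(C)C)C(C)C)cc(O[Si](C(C)C)(C(C)C)C(C)C)c2)ccc1O[Si](C)(C)C(C)(C)C | intermediate
26 | (3E,4R,5R)-5-(3,4-dihydroxyphenyl)-4-(3,5-dihydroxyphenyl)-3-[(4-hydroxy-3-methoxyphenyl)methylidene]oxolan-2-one | COc1cc(/C=C2/C(=O)O[C@@H](c3ccc(O)c(O)c3)[C@@H]2c2cc(O)cc(O)c2)ccc1O | target

## Step count and risks

Total steps: 12. Longest linear sequence: 7 (steps 1 → 2 → 3 → 6 → 7 → 11 → 12).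

**Step 6 (stereoconvergent nickel arylation).** Risks are low ee with the β-ester side chain, and loss of HBr from 7 to the aroylacrylate. The fallback sets out from 7 and 11 and moves the stereocontrol off the nickel step. The same radical Negishi coupling is run with an achiral ligand (NiCl2·glyme, 4,4'-di-tert-butyl-2,2'-bipyridine) to give racemic keto ester F1. Its labile centre is then resolved dynamically by asymmetric transfer hydrogenation (RuCl[(S,S)-TsDPEN](p-cymene), HCO2H/Et3N, 40 °C), which reduces the matched (3S) enantiomer in the Felkin–Anh sense to syn hydroxy ester F2. Mesylation (MsCl, Et3N, CH2Cl2, −20 → 25 °C) gives benzylic mesylate F3, which is displaced by the ester carbonyl oxygen with inversion at the carbinol carbon (methyl lost to mesylate). The fallback comes back to the route at trans lactone 16.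

**Step 7 (oxazaborolidine reduction).** The catalyst must override the substrate's Felkin–Anh preference, which leads to the cis lactone, and the α-branched alkyl group may compete with the aryl as the large group. The fallback sets out from 14 and uses substrate control followed by thermodynamic control. LiBH(s-Bu)3 in THF at −78 °C gives lithium alkoxide F4, which cyclises on warming to cis lactone F5. BF3·OEt2 (20 mol%, CH2Cl2, −20 → 0 °C) then epimerises C5 by reversible ionisation of the p-silyloxybenzylic C–O bond to the more stable trans isomer. The fallback comes back at 16.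

**Step 11 (aldol condensation).** C3 is hindered by the neighbouring C4 aryl group, so retro-aldol or incomplete elimination is possible. The fallback sets out from 16 and replaces the aldol by an olefination. Lithium diisopropylamide (3 equiv) and ClP(O)(OEt)2 in THF (−78 → 0 °C) give enol phosphate F6, which rearranges under the excess base (1,3-phosphoryl shift from O to C) to phosphonate F7. Horner–Wadsworth–Emmons reaction of F7 with aldehyde 22 (NaH, THF, 0 °C) gives the (E)-arylidene lactone. The fallback comes back at 25.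

## Further compounds

F1 | step 6 | racemic methyl 4-[3,4-bis(TBS-oxy)phenyl]-3-[3,5-bis(TIPS-oxy)phenyl]-4-oxobutanoate | COC(=O)CC(c1cc(O[Si](C(C)C)(C(C)C)C(C)C)cc(O[Si](C(C)C)(C(C)C)C(C)C)c1)C(=O)c1ccc(O[Si](C)(C)C(C)(C)C)c(O[Si](C)(C)C(C)(C)C)c1
F2 | step 6 | methyl (3S,4S)-4-[3,4-bis(TBS-oxy)phenyl]-3-[3,5-bis(TIPS-oxy)phenyl]-4-hydroxybutanoate | COC(=O)C[C@@H](c1cc(O[Si](C(C)C)(C(C)C)C(C)C)cc(O[Si](C(C)C)(C(C)C)C(C)C)c1)[C@H](O)c1ccc(O[Si](C)(C)C(C)(C)C)c(O[Si](C)(C)C(C)(C)C)c1
F3 | step 6 | methyl (3S,4S)-4-[3,4-bis(TBS-oxy)phenyl]-3-[3,5-bis(TIPS-oxy)phenyl]-4-(methanesulfonyloxy)butanoate | COC(=O)C[C@@H](c1cc(O[Si](C(C)C)(C(C)C)C(C)C)cc(O[Si](C(C)C)(C(C)C)C(C)C)c1)[C@H](OS(C)(=O)=O)c1ccc(O[Si](C)(C)C(C)(C)C)c(O[Si](C)(C)C(C)(C)C)c1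
F4 | step 7 | lithium alkoxide of methyl (3S,4S)-4-[3,4-bis(TBS-oxy)phenyl]-3-[3,5-bis(TIPS-oxy)phenyl]-4-hydroxybutanoate | COC(=O)C[C@@H](c1cc(O[Si](C(C)C)(C(C)C)C(C)C)cc(O[Si](C(C)C)(C(C)C)C(C)C)c1)[C@H](O[Li])c1ccc(O[Si](C)(C)C(C)(C)C)c(O[Si](C)(C)C(C)(C)C)c1
F5 | step 7 | (4S,5S)-5-[3,4-bis(TBS-oxy)phenyl]-4-[3,5-bis(TIPS-oxy)phenyl]oxolan-2-one (cis) | O=C1C[C@@H](c2cc(O[Si](C(C)C)(C(C)C)C(C)C)cc(O[Si](C(C)C)(C(C)C)C(C)C)c2)[C@@H](c2ccc(O[Si](C)(C)C(C)(C)C)c(O[Si](C)(C)C(C)(C)C)c2)O1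
F6 | step 11 | diethyl enol phosphate of lactone 16 (4,5-trans) | CCOP(=O)(OCC)OC1=C[C@@H](c2cc(O[Si](C(C)C)(C(C)C)C(C)C)cc(O[Si](C(C)C)(C(C)C)C(C)C)c2)[C@H](c2ccc(O[Si](C)(C)C(C)(C)C)c(O[Si](C)(C)C(C)(C)C)c2)O1
F7 | step 11 | diethyl {5-[3,4-bis(TBS-oxy)phenyl]-4-[3,5-bis(TIPS-oxy)phenyl]-2-oxooxolan-3-yl}phosphonate (4,5-trans, mixture at C3) | CCOP(=O)(OCC)C1C(=O)O[C@@H](c2ccc(O[Si](C)(C)C(C)(C)C)c(O[Si](C)(C)C(C)(C)C)c2)[C@@H]1c1cc(O[Si](C(C)C)(C(C)C)C(C)C)cc(O[Si](C(C)C)(C(C)C)C(C)C)c1
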